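(The rate constants come from no measurement; the flask was simulated.)

A neighbouring flask with 0.3 mol% of initiator runs beside this one, and one quantity should serve for both.

    free monomer + initiator → living end + monomer in chains (k1 = 1.10 /M/s)
    free monomer + living end → monomer in chains + living end, rate k2*[living end]*[free monomer] (k2 = 4.19 /M/s)
    2 initiator → spent initiator (k3 = 6.05 /M/s)

free monomer 0.20 M (fed, over 20 s); initiator 0.5 mol%; time 2.5 min; the fed solution adds 0.10 times the starting volume

- for a step with 2 of a species take k times the square, and two of it per event
- charges are per starting volume, the dose included; the dosed solution carries all of it
- the average divides the monomer in chains by the number of chains begun, living and dead together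
- run time (flask): 2.5 min

- average number of monomer units in a chain (chains begun, living or dead) at 2.5 min
- part of the free monomer that has reacted at 2.5 min

Chain growth consumes free monomer at 4.19 /M/s times the living end L times the free monomer, so while L stands still the loss is pseudo-first-order, and L is the concentration to find. A first guess turns the whole initiator charge, 0.00100 M, into living ends. But initiator also pairs off while free monomer trickles in at 0.0100 M/s. With free monomer rising steadily, capture needs a time of about τ = 13.5 s, shorter than the feed. Pairing at the full charge for τ would take 16.3 % of the initiator, but initiator falls meanwhile, so the estimate here is f = 8.16 %, half of that.

Diluted by the feed, L is 8.35 × 10⁻⁴ M, and the half-life of free monomer under the living ends is ln(2)/(k × L) = 3.30 min, with k the growth constant. Should the clock start at zero? Living ends are still forming then, so this reckoning starts it at τ. The last free monomer arrives 6.52 s later, which is small against that half-life. This gives a conversion of 38.0 %. Dilution cancels in the chain length, which is conversion over loading times (1 − f), or 82.7.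

The forecast gives 83 (78 to 88) and 37.6 % (35 % to 40 %), with living ends that “consume monomer at roughly 0.0034 per second for the remaining 130 s”. The clock here starts earlier, at τ, and the conversion reckoned above is higher than the forecast's.

The simulation gives 83.0 and 37.7 %.

In this flask at 2.50 min, the half-life of free monomer by chain growth is 3.3 min, shorter than its 11 min by step 1 alone with initiator held at its charge, and free monomer stands at 62.3 % of its charge beside 8.26 × 10⁻⁴ M of living end. For the neighbour, f scales with the charge to 4.89 %, so L is 5.19 × 10⁻⁴ M, the half-life stretches to 5.31 min, and the conversion comes to 25.7 %; that neighbour flask ends at 25.5 %.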